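**Assumption:** the target, 4-hydroxy-3-[(2E,6E)-3,7-dimethyl-9-(2,6,6-trimethylcyclohex-1-enyl)nona-2,6-dienyl]benzoic acid (C27H38O3), has no stereocentre and is achiral. The only stereochemistry to control is the two E trisubstituted alkenes. Compound 7 is taken as a catalogue building block; if it is not available, it is one Blanc chloromethylation from methyl 4-methoxybenzoate.

## Retrosynthetic overview
1. Target 9 comes from bis-O-methyl compound 8 by one non-acidic double demethylation (ester and aryl ether).
2. Compound 8 is cut at the ArCH2–CH= bond (C1'–C2') into benzyl chloride 7 and the E-alkenylalane from enyne 6. The carboalumination sets the 2'E alkene.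
3. Enyne 6 is cut at the =CH–CH2 bond (C6'–C5') into E-vinyl iodide 3 and the TMS-homopropargylzinc from 4 (Negishi 1,5-enyne synthesis).
4. Vinyl iodide 3 comes from alkyne 2 by carboalumination/iodination, which sets the 6'E alkene. Alkyne 2 comes from dihydro-β-ionone 1.
5. No ring is formed in the route. The trimethylcyclohexene (in 1) and the arene (in 7) are both purchased intact.

## Route

**Step 1**
Reactants: 1, dihydro-β-ionone [4-(2,6,6-trimethylcyclohex-1-enyl)butan-2-one]
Product: 2, 2-(but-3-yn-1-yl)-1,3,3-trimethylcyclohex-1-ene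
Conditions: LDA (1.1 equiv), THF, −78 °C; ClP(O)(OEt)2 (1.15 equiv), −78 °C → rt; then add to LDA (2.3 equiv), THF, −78 °C → rt; aq. NH4Cl
Reagents that add atoms: none
Why: Kinetic deprotonation at the methyl group gives the terminal enol diethyl phosphate, and LDA eliminates phosphate from it to give the acetylide (Negishi methyl ketone → terminal alkyne conversion); the tetrasubstituted ring alkene is inert and no stereoelement is created.

**Step 2**
Reactants: 2
Product: 3, 2-[(3E)-4-iodo-3-methylbut-3-en-1-yl]-1,3,3-trimethylcyclohex-1-ene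
Conditions: Me3Al (2 equiv), Cp2ZrCl2 (0.25 equiv), CH2Cl2, 0 °C → rt, 12 h; then I2 (1.3 equiv), THF, −30 → 0 °C; aq. Na2S2O3
Reagents that add atoms: trimethylaluminium, C[Al](C)C (adds CH3); iodine, II (adds I)
Why: In the Negishi Zr-catalysed carboalumination, Me–Al adds syn across the terminal alkyne with Al at the terminus, and iodinolysis proceeds with retention, giving the E vinyl iodide (≥98%) that becomes the 6'E alkene.

**Step 3**
Reactants: 3; 4, (4-bromobut-1-yn-1-yl)trimethylsilane
Product: 5, trimethyl[(5E)-6-methyl-8-(2,6,6-trimethylcyclohex-1-enyl)oct-5-en-1-yn-1-yl]silane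
Conditions: 4 (1.5 equiv), Mg, THF; anhydrous ZnBr2, 0 °C; then 3, PdCl2(dppf) (3 mol %) or Pd(PPh3)4 (5 mol %), THF, rt
Reagents that add atoms: 4, C[Si](C)(C)C#CCCBr (adds the CH2CH2C≡C–SiMe3 unit)
Why: Negishi sp3–sp2 cross-coupling of a homopropargylzinc with an alkenyl iodide proceeds with full retention of alkene geometry and little β-hydride elimination, giving the 1,5-enyne directly.

**Step 4**
Reactants: 5
Product: 6, 1,3,3-trimethyl-2-[(3E)-3-methyloct-3-en-7-yn-1-yl]cyclohex-1-ene
Conditions: K2CO3, MeOH, rt
Reagents that add atoms: none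
Why: Methoxide-mediated protodesilylation cleaves only the alkynyl C–Si bond and leaves both alkenes untouched.

**Step 5**
Reactants: 6; 7, methyl 3-(chloromethyl)-4-methoxybenzoate
Product: 8, methyl 3-[(2E,6E)-3,7-dimethyl-9-(2,6,6-trimethylcyclohex-1-enyl)nona-2,6-dien-1-yl]-4-methoxybenzoate
Conditions: 6 (1.1 equiv), Me3Al (2 equiv), Cp2ZrCl2 (0.25 equiv), ClCH2CH2Cl, 0 °C → rt; strip solvent and excess Me3Al in vacuo, triturate with hexane to remove Zr salts; then 7 (1.0 equiv), NiCl2(PPh3)2 (5 mol %)/n-BuLi (10 mol %), THF, −20 °C → rt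
Reagents that add atoms: trimethylaluminium, C[Al](C)C (adds CH3); 7, COC(=O)c1ccc(OC)c(CCl)c1 (adds the ArCH2 unit)
Why: A second syn carboalumination sets the 2'E alkene, and Ni(0)-catalysed alkenylalane–benzyl chloride cross-coupling transfers the alkenyl group with retention; the tri- and tetrasubstituted alkenes do not carbometalate, and the THF-complexed alane does not attack the methyl ester once free Me3Al has been removed.

**Step 6**
Reactants: 8
Product: 9, cacospongin D
Conditions: NaSEt (8 equiv), DMF, 130–140 °C, Ar, 4–6 h; then cold 1 M citric acid/HCl to pH ~3, extract with EtOAc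
Reagents that add atoms: none (two O–CH3 groups are removed; protons come from work-up)
Why: The soft thiolate attacks both O-methyl groups by SN2 (ester first, then aryl ether; Feutrill–Mirrington type demethylation), and because the medium is non-acidic there is no chroman formation from the o-allylphenol, no polyene cyclisation and no E/Z erosion.

## Compound list
1 | dihydro-β-ionone, 4-(2,6,6-trimethylcyclohex-1-enyl)butan-2-one | CC1=C(CCC(C)=O)C(C)(C)CCC1 | starting material
2 | 2-(but-3-yn-1-yl)-1,3,3-trimethylcyclohex-1-ene | CC1=C(CCC#C)C(C)(C)CCC1 | intermediate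
3 | 2-[(3E)-4-iodo-3-methylbut-3-en-1-yl]-1,3,3-trimethylcyclohex-1-ene | CC1=C(CC/C(C)=C/I)C(C)(C)CCC1 | intermediate
4 | (4-bromobut-1-yn-1-yl)trimethylsilane | C[Si](C)(C)C#CCCBr | starting material
5 | trimethyl[(5E)-6-methyl-8-(2,6,6-trimethylcyclohex-1-enyl)oct-5-en-1-yn-1-yl]silane | CC1=C(CC/C(C)=C/CCC#C[Si](C)(C)C)C(C)(C)CCC1 | intermediate
6 | 1,3,3-trimethyl-2-[(3E)-3-methyloct-3-en-7-yn-1-yl]cyclohex-1-ene | CC1=C(CC/C(C)=C/CCC#C)C(C)(C)CCC1 | intermediate
7 | methyl 3-(chloromethyl)-4-methoxybenzoate | COC(=O)c1ccc(OC)c(CCl)c1 | starting material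
8 | methyl 3-[(2E,6E)-3,7-dimethyl-9-(2,6,6-trimethylcyclohex-1-enyl)nona-2,6-dien-1-yl]-4-methoxybenzoate | CC1=C(CC/C(C)=C/CC/C(C)=C/Cc2cc(C(=O)OC)ccc2OC)C(C)(C)CCC1 | intermediate
9 | cacospongin D, 4-hydroxy-3-[(2E,6E)-3,7-dimethyl-9-(2,6,6-trimethylcyclohex-1-enyl)nona-2,6-dien-1-yl]benzoic acid | CC1=C(CC/C(C)=C/CC/C(C)=C/Cc2cc(C(=O)O)ccc2O)C(C)(C)CCC1 | target

## Summary
Total step count: 6
Longest linear sequence: 6 (1 → 2 → 3 → 5 → 6 → 8 → 9)

**Three steps most likely to fail, each with a fallback:**
1. **Step 6, double demethylation at about 135 °C.** The reaction may be incomplete, or the doubly activated ArCH2–CH= unit may suffer.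
   - Fallback: change the protecting-group strategy.
   - Use methyl 3-(bromomethyl)-4-(tert-butyldimethylsilyloxy)benzoate in Step 5. It is made from methyl 4-hydroxy-3-methylbenzoate with TBSCl/imidazole, then NBS/AIBN.
   - The end game then becomes LiOH in aq. THF/MeOH at ≤50 °C, which removes both the aryl silyl ether and the ester.
2. **Step 5, alkenylalane/benzyl chloride coupling in the presence of an ester.** The risks are Al-promoted methylation of the o-methoxybenzyl chloride and Ni poisoning by Zr residues.
   - Fallback: reverse the polarity.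
   - Quench the alane with I2 to give the E vinyl iodide.
   - Couple that iodide (Pd, Negishi) with the ester-tolerant benzylzinc chloride made from 7 with Zn/LiCl.
3. **Step 1, ketone to terminal alkyne.** The risks are methyl versus methylene enolisation and allene or internal alkyne by-products.
   - Fallback: build 2 by C–C bond formation instead.
   - Convert β-cyclocitral to β-cyclogeranyl bromide (NaBH4, then PBr3).
   - Alkylate the bromide with lithiated 1-(trimethylsilyl)propyne, then remove the silyl group with K2CO3/MeOH.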